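**Plan**

- Numbering: azulene numbering for the carbocycle (C1–C3, C3a, C4–C8, C8a); C1′–C5′ for the side chain, counted outward from C5.
- Retrosynthesis: the acetate and the C4′ carbinol (CBS) go first, then C2′–C3′ (Mukaiyama aldol); the C7 carbinol and the C8 methylidene go back to an α-silyloxy ketone, and C4–OH/C5–H to a cyclic enol ether. C6–C7 and C3a–C8a are then cut together in a (4+3) cycloaddition, followed by O–C4 (alkynol cycloisomerisation), C4–C5 (Sonogashira) and C1–C8a (alkylation).
- Enabling feature: the seven-membered ring carries oxygen on C4 and C7 and a masked carbonyl (=CH2) on C8. C7–C8–C8a is therefore a 1-oxy-2-silyloxyallyl cation (a (Z)-2-silyloxy-2-enal), C3a–C4–C5–C6 is a 2-oxy-1,3-diene, and the Z-alkene C2=C3 of the cyclopentene is a ready three-atom tether between C8a and C3a.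
- Forward: dioxin 7 (masked enal, from a cheap Z-enynol) and vinyl iodide 14 (from hydroxy ester 8) are coupled. Retro-hetero-Diels–Alder unmasks the enal, gold cycloisomerisation builds a temporary oxolane that locks the diene s-cis, and the (4+3) step closes the cyclopentene and the cycloheptanone at once. The oxolane is then hydrolysed and the side chain is grown from the alcohol it releases.
- Stereochemistry: C1′ comes from 8 and, through the temporary oxolane, directs the diene face (C3a) and the protonation at C5. The planar tether enforces the trans ring fusion (C8a). C4 follows from hydride attack anti to the side chain, C7 and C4′ from CBS reagents, and C2′ from a Felkin-selective aldol.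

Key step: step 12

Assumption: the target is taken exactly as the SMILES reads, that is a trans-fused (3aR,4S,5R,7S,8aS) core with a (1′S,2′S,4′R) side chain; compounds 1, 3, 8 and 26 are taken as commercial.

**Step 1**
Reactants: 1 (Z)-3-methylpent-2-en-4-yn-1-ol
Product: 2 (Z)-5-bromo-3-methylpent-3-en-1-yne
Conditions: PBr3 (0.4 equiv), pyridine (cat.), Et2O, −20 → 0 °C
Reagents that add atoms: phosphorus tribromide, BrP(Br)Br
Why: SN2-type bromination of the primary allylic alcohol with PBr3 at low temperature should leave the Z-alkene and the terminal alkyne untouched.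

**Step 2**
Reactants: 3 2,2-dimethyl-1,3-dioxan-5-one
Product: 4 2,2-dimethyl-1,3-dioxan-5-one N,N-dimethylhydrazone
Conditions: Me2NNH2 (1.2 equiv), cyclohexane, 4 Å MS, rt → 50 °C
Reagents that add atoms: 1,1-dimethylhydrazine, CN(C)N
Why: Condensation to the hydrazone, whose aza-enolate should allow the clean mono-C-alkylation that the self-condensing dioxanone enolate does not.

**Step 3**
Reactants: 4 2,2-dimethyl-1,3-dioxan-5-one N,N-dimethylhydrazone; 2 (Z)-5-bromo-3-methylpent-3-en-1-yne
Product: 6 2,2-dimethyl-4-[(Z)-3-methylpent-2-en-4-yn-1-yl]-1,3-dioxan-5-one (racemic), via alkylated hydrazone 5 (not isolated)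
Conditions: LiN(i-Pr)2, THF, −78 °C; 2, −78 → −30 °C; then sat. aq. oxalic acid, Et2O, 0 °C → rt
Reagents that add atoms: water, O
Why: Aza-enolate alkylation (SN2 at the primary allylic carbon, Z geometry kept) followed by hydrolysis of the hydrazone; the new centre is made racemic on purpose because it becomes sp2 in step 10.

**Step 4**
Reactants: 6 2,2-dimethyl-4-[(Z)-3-methylpent-2-en-4-yn-1-yl]-1,3-dioxan-5-one
Product: 7 tert-butyl{[2,2-dimethyl-4-((Z)-3-methylpent-2-en-4-yn-1-yl)-4H-1,3-dioxin-5-yl]oxy}dimethylsilane (racemic)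
Conditions: LiN(SiMe3)2 (1.05 equiv), THF, −78 °C; TBSOTf, −78 °C; Et3N quench
Reagents that add atoms: tert-butyldimethylsilyl trifluoromethanesulfonate, CC(C)(C)[Si](C)(C)OS(=O)(=O)C(F)(F)F
Why: Kinetic deprotonation at the unsubstituted ring CH2 and O-silylation (silyl enol ether formation) should give the 5-silyloxy-4H-1,3-dioxin, a heat-labile mask of a (Z)-2-silyloxy-2-enal.

**Step 5**
Reactants: 8 methyl (R)-3-hydroxy-2-methylpropanoate
Product: 9 methyl (R)-3-[(tert-butyldimethylsilyl)oxy]-2-methylpropanoate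
Conditions: TBSCl, imidazole, CH2Cl2, 0 °C → rt
Reagents that add atoms: tert-butyldimethylsilyl chloride, CC(C)(C)[Si](C)(C)Cl
Why: Standard silylation of the primary alcohol.

**Step 6**
Reactants: 9 methyl (R)-3-[(tert-butyldimethylsilyl)oxy]-2-methylpropanoate
Product: 11 (S)-tert-butyldimethyl[(2-methylbut-3-yn-1-yl)oxy]silane, via aldehyde 10 (not isolated)
Conditions: i-Bu2AlH (1.1 equiv), CH2Cl2, −78 °C; then MeOH, K2CO3, MeC(O)C(N2)P(O)(OMe)2, 0 °C → rt
Reagents that add atoms: dimethyl (1-diazo-2-oxopropyl)phosphonate, CC(=O)C(=[N+]=[N-])P(=O)(OC)OC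
Why: Partial reduction of the ester (tetrahedral aluminate stable at −78 °C) and Seyferth–Gilbert homologation with the Ohira–Bestmann reagent in one flask; the carbonate base and low temperature should preserve the α-stereocentre.

**Step 7**
Reactants: 11 (S)-tert-butyldimethyl[(2-methylbut-3-yn-1-yl)oxy]silane
Product: 13 (R)-tert-butyl[(3-iodo-2-methylbut-3-en-1-yl)oxy]dimethylsilane, via alkenylborane 12 (not isolated)
Conditions: B-iodo-9-BBN (1.1 equiv), pentane, −20 → 0 °C; then AcOH, 0 °C
Reagents that add atoms: B-iodo-9-borabicyclo[3.3.1]nonane, IB1C2CCCC1CCC2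
Why: Syn iodoboration places iodine on the internal alkyne carbon and protodeboronation with acetic acid should then give the 2-iodo-1-alkene (formal Markovnikov addition of HI).

**Step 8**
Reactants: 13 (R)-tert-butyl[(3-iodo-2-methylbut-3-en-1-yl)oxy]dimethylsilane
Product: 14 (R)-3-iodo-2-methylbut-3-en-1-ol
Conditions: Bu4NF, THF, 0 °C
Reagents that add atoms: none
Why: Fluoride-mediated desilylation frees the primary alcohol that later serves as the internal nucleophile of step 11.

**Step 9**
Reactants: 7 tert-butyl{[2,2-dimethyl-4-((Z)-3-methylpent-2-en-4-yn-1-yl)-4H-1,3-dioxin-5-yl]oxy}dimethylsilane; 14 (R)-3-iodo-2-methylbut-3-en-1-ol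
Product: 15 (2S,6Z)-8-[5-(tert-butyldimethylsilyloxy)-2,2-dimethyl-4H-1,3-dioxin-4-yl]-2,6-dimethyl-3-methylideneoct-6-en-4-yn-1-ol (both dioxin epimers)
Conditions: Pd(PPh3)4 (3 mol %), CuI (6 mol %), Et3N, THF, rt
Reagents that add atoms: none
Why: Sonogashira coupling of the terminal enyne with the vinyl iodide joins C4 to C5; amine base and room temperature should be compatible with the silyl enol ether and the free alcohol.

**Step 10**
Reactants: 15 (2S,6Z)-8-[5-(tert-butyldimethylsilyloxy)-2,2-dimethyl-4H-1,3-dioxin-4-yl]-2,6-dimethyl-3-methylideneoct-6-en-4-yn-1-ol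
Product: 16 (2Z,5Z,10S)-2-[(tert-butyldimethylsilyl)oxy]-11-hydroxy-6,10-dimethyl-9-methylideneundeca-2,5-dien-7-ynal
Conditions: toluene (0.02 M), 110 °C
Reagents that add atoms: none
Why: Retro-hetero-Diels–Alder reaction of the 5-silyloxy-4H-1,3-dioxin expels acetone and should unveil the (Z)-2-silyloxy-2-enal (the dioxin C4 substituent turns outward in the oxadiene), both dioxin epimers converging.

**Step 11**
Reactants: 16 (2Z,5Z,10S)-2-[(tert-butyldimethylsilyl)oxy]-11-hydroxy-6,10-dimethyl-9-methylideneundeca-2,5-dien-7-ynal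
Product: 17 (2Z,5Z)-2-[(tert-butyldimethylsilyl)oxy]-6-methyl-7-[(2Z,4S)-4-methyl-3-methylideneoxolan-2-ylidene]hepta-2,5-dienal
Conditions: (Ph3P)AuNTf2 (2 mol %), 2,6-di-tert-butylpyridine (5 mol %), CH2Cl2, 0 °C; filtration through basic alumina, used at once
Reagents that add atoms: none
Why: Gold-catalysed 5-exo-dig hydroalkoxylation (anti addition of O–H across the alkyne) should close the temporary oxolane and give the (Z)-alkylidene enol ether, an s-cis-locked 2-oxy-1,3-diene.

**Step 12**
Reactants: 17 (2Z,5Z)-2-[(tert-butyldimethylsilyl)oxy]-6-methyl-7-[(2Z,4S)-4-methyl-3-methylideneoxolan-2-ylidene]hepta-2,5-dienal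
Product: 18 tricyclic (4+3) adduct: (3aR,7R,8aS)-7-[(tert-butyldimethylsilyl)oxy]-3-methyl-8-oxo hydroazulene (C2=C3 alkene, trans ring fusion) whose C4=C5 bond is part of a 2,3-dihydrofuran (O on C4, ring CH2 = C2′, ring CH(CH3) = C1′, S)
Conditions: Sc(OTf)3 (10 mol %), 2,6-di-tert-butylpyridine (20 mol %), CH2Cl2 (0.005 M), −78 → −30 °C; Et3N quench
Reagents that add atoms: none
Why: Proposed new method: Sc(OTf)3 binds the aldehyde of the (Z)-2-silyloxy-2-enal and turns C7–C8–C8a into a 1-oxy-2-silyloxyallyl cation; the nucleophilic terminus C3a of the locked 2-oxydiene attacks C8a, C7 then closes on C6, and the TBS group passes from the oxygen on C8 to that on C7, which frees the catalyst (concerted-asynchronous or stepwise (4+3) cycloaddition). The closest known reaction types are the Lewis-acid-promoted intermolecular (4+3) cycloaddition of (Z)-2-silyloxy-2-enals with dienes and the intramolecular (4+3) cycloaddition of alkoxyallyl cations; new here are the tethering of this cation type and the oxolane-locked diene. The cyclopentene closes by 5-exo-trig attack of the enol-ether carbon on the enal β-carbon, the cycloheptanone by 7-endo-trig return of C7 onto the allyl-oxocarbenium terminus C6. C3a should be set by approach anti to the methyl group on the temporary oxolane; C8a by the extended transition state that the planar Z-alkene tether imposes (tether bonds at C3a and C8a eclipsed, hence trans fusion); C7 by the W-shaped cation (OTBS cis to C1), a centre that is not relied on and is reset in steps 16 and 17. The step needs (4+3) instead of (4+2) closure and one diene face: the 2-silyloxy group stabilises the charge at C8 as an oxocarbenium ion and makes C7, not C8, the nucleophilic carbon of the second closure, the oxolane keeps the diene s-cis, and the three-atom tether lets only C3a reach C8a.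

**Step 13**
Reactants: 18 tricyclic (4+3) adduct
Product: 19 8-methylidene analogue of 18 (C8=O replaced by C8=CH2)
Conditions: Cp2TiMe2 (3 equiv), toluene/THF, 65 °C, dark
Reagents that add atoms: dimethyltitanocene, C[Ti](C)(C1C=CC=C1)C1C=CC=C1
Why: Petasis methylenation should convert the hindered, enolisable C8 ketone under non-basic conditions, so that C8a, C3a and the acid-labile enol ether survive.

**Step 14**
Reactants: 19 8-methylidene analogue of 18
Product: 20 (3aR,5R,7R,8aS)-7-hydroxy-5-[(2S)-1-hydroxypropan-2-yl]-3-methyl-8-methylidene-3a,5,6,7,8,8a-hexahydroazulen-4(1H)-one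
Conditions: aq. HF (48 %)/MeCN 1:19, 0 °C → rt
Reagents that add atoms: water, O
Why: Acid hydrolysis of the cyclic enol ether (protonation at C5, then collapse of the hemiketal) frees the C4 ketone and the C2′ alcohol and removes the TBS group; the proton should enter C5 anti to the adjacent oxolane methyl group (kinetic protonation from the less hindered face), which gives (5R).

**Step 15**
Reactants: 20 hydroxy ketone
Product: 21 (3aR,4S,5R,7R,8aS)-5-[(2S)-1-hydroxypropan-2-yl]-3-methyl-8-methylidene-1,3a,4,5,6,7,8,8a-octahydroazulene-4,7-diol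
Conditions: LiBH(s-Bu)3 (4 equiv), THF, −78 °C
Reagents that add atoms: none
Why: Substrate-controlled reduction with a bulky hydride: attack anti to the C5 side chain should give the (4S) alcohol cis to that chain, and the ketone is reduced at once to forestall migration of the C2=C3 double bond into conjugation.

**Step 16**
Reactants: 21 triol (C7 epimeric)
Product: 22 (3aR,4S,5R,8aS)-4-hydroxy-5-[(2S)-1-hydroxypropan-2-yl]-3-methyl-8-methylidene-3a,4,5,6,8,8a-hexahydroazulen-7(1H)-one
Conditions: activated MnO2 (20 equiv), CH2Cl2, rt; used directly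
Reagents that add atoms: none
Why: Chemoselective MnO2 oxidation of the allylic C7 alcohol (the saturated secondary and the primary hydroxyl stay) erases the C7 configuration delivered by the cycloaddition, whichever it is.

**Step 17**
Reactants: 22 enone diol
Product: 23 (3aR,4S,5R,7S,8aS)-5-[(2S)-1-hydroxypropan-2-yl]-3-methyl-8-methylidene-1,3a,4,5,6,7,8,8a-octahydroazulene-4,7-diol
Conditions: (R)-2-methyl-CBS-oxazaborolidine (20 mol %), catecholborane (3.5 equiv), toluene, −78 °C
Reagents that add atoms: none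
Why: Corey–Bakshi–Shibata reduction: with the methylidene-bearing carbon as the large group the (R)-oxazaborolidine should give the (7S) allylic alcohol by reagent control, and 1,2-reduction is expected at −78 °C.

**Step 18**
Reactants: 23 triol
Product: 24 tris(triethylsilyl) ether of 23
Conditions: TESOTf (3.6 equiv), 2,6-lutidine, CH2Cl2, −78 → 0 °C
Reagents that add atoms: triethylsilyl trifluoromethanesulfonate, CC[Si](CC)(CC)OS(=O)(=O)C(F)(F)F
Why: Exhaustive silylation protects the two secondary hydroxyls for the later acetylation and turns the primary one into the TES ether that step 19 oxidises.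

**Step 19**
Reactants: 24 tris(triethylsilyl) ether
Product: 25 (2S)-2-[(3aR,4S,5R,7S,8aS)-3-methyl-8-methylidene-4,7-bis(triethylsilyloxy)-1,3a,4,5,6,7,8,8a-octahydroazulen-5-yl]propanal
Conditions: (COCl)2, DMSO, CH2Cl2, −78 → −40 °C; then Et3N, −78 → 0 °C
Reagents that add atoms: none
Why: Swern conditions cleave and oxidise a primary TES ether directly to the aldehyde while secondary TES ethers survive (chemoselective Swern oxidation of primary silyl ethers); C1′ should not epimerise at low temperature.

**Step 20**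
Reactants: 26 3-methylbut-3-en-2-one
Product: 27 trimethyl[(3-methylbuta-1,3-dien-2-yl)oxy]silane
Conditions: TMSOTf, Et3N, Et2O, 0 °C; distillation
Reagents that add atoms: trimethylsilyl trifluoromethanesulfonate, C[Si](C)(C)OS(=O)(=O)C(F)(F)F
Why: Soft enolisation and O-silylation of the methyl ketone give the enol silane for the aldol step.

**Step 21**
Reactants: 25 aldehyde; 27 trimethyl[(3-methylbuta-1,3-dien-2-yl)oxy]silane
Product: 28 (5S,6S)-5-hydroxy-2-methyl-6-[(3aR,4S,5R,7S,8aS)-3-methyl-8-methylidene-4,7-bis(triethylsilyloxy)-1,3a,4,5,6,7,8,8a-octahydroazulen-5-yl]hept-1-en-3-one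
Conditions: BF3·OEt2 (1.2 equiv), CH2Cl2, −78 °C; aq. NaHCO3
Reagents that add atoms: none
Why: Mukaiyama aldol addition through an open transition state; Felkin–Anh control by C1′ (ring as the large group) should give the 1′,2′-syn adduct, that is (2′S).

**Step 22**
Reactants: 28 β-hydroxy enone
Product: 29 (2S,3S)-6-methyl-2-[(3aR,4S,5R,7S,8aS)-3-methyl-8-methylidene-4,7-bis(triethylsilyloxy)-1,3a,4,5,6,7,8,8a-octahydroazulen-5-yl]-5-oxohept-6-en-3-yl acetate
Conditions: Ac2O, pyridine, 0 °C → rt
Reagents that add atoms: acetic anhydride, CC(=O)OC(C)=O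
Why: Acetylation of the only free hydroxyl under mild conditions, without a strong base that could eliminate the β-acetoxy ketone.

**Step 23**
Reactants: 29 β-acetoxy enone
Product: 30 (2S,3S,5R)-5-hydroxy-6-methyl-2-[(3aR,4S,5R,7S,8aS)-3-methyl-8-methylidene-4,7-bis(triethylsilyloxy)-1,3a,4,5,6,7,8,8a-octahydroazulen-5-yl]hept-6-en-3-yl acetate
Conditions: (S)-2-methyl-CBS-oxazaborolidine (20 mol %), catecholborane (2 equiv), toluene, −78 °C
Reagents that add atoms: none
Why: Corey–Bakshi–Shibata reduction of the α-substituted enone: with isopropenyl as the large group the (S)-oxazaborolidine should give the (4′R) allylic alcohol, and catecholborane at −78 °C spares the alkenes and the acetate.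

**Step 24**
Reactants: 30 bis(triethylsilyl) ether
Product: 31 (2S,3S,5R)-2-[(3aR,4S,5R,7S,8aS)-4,7-dihydroxy-3-methyl-8-methylidene-1,3a,4,5,6,7,8,8a-octahydroazulen-5-yl]-5-hydroxy-6-methylhept-6-en-3-yl acetate (target)
Conditions: HF·pyridine, pyridine, THF, 0 °C → rt
Reagents that add atoms: none
Why: Buffered fluoride desilylation removes both TES ethers without base, so the acetate should not migrate to the 1,3-related hydroxyl.

**Compound list**

1 | (Z)-3-methylpent-2-en-4-yn-1-ol | C#C/C(C)=C\CO | starting material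
2 | (Z)-5-bromo-3-methylpent-3-en-1-yne | C#C/C(C)=C\CBr | intermediate
3 | 2,2-dimethyl-1,3-dioxan-5-one | CC1(C)OCC(=O)CO1 | starting material
4 | 2,2-dimethyl-1,3-dioxan-5-one N,N-dimethylhydrazone | CN(C)N=C1COC(C)(C)OC1 | intermediate
5 | alkylated hydrazone: N,N-dimethylhydrazone of 6 (racemic) | CN(C)N=C1COC(C)(C)OC1C/C=C(C)\C#C | intermediate
6 | 2,2-dimethyl-4-[(Z)-3-methylpent-2-en-4-yn-1-yl]-1,3-dioxan-5-one (racemic) | CC1(C)OCC(=O)C(C/C=C(C)\C#C)O1 | intermediate
7 | tert-butyl{[2,2-dimethyl-4-((Z)-3-methylpent-2-en-4-yn-1-yl)-4H-1,3-dioxin-5-yl]oxy}dimethylsilane (racemic) | CC1(C)OC=C(O[Si](C)(C)C(C)(C)C)C(C/C=C(C)\C#C)O1 | intermediate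
8 | methyl (R)-3-hydroxy-2-methylpropanoate | OC[C@@H](C)C(=O)OC | starting material
9 | methyl (R)-3-[(tert-butyldimethylsilyl)oxy]-2-methylpropanoate | CC(C)(C)[Si](C)(C)OC[C@@H](C)C(=O)OC | intermediate
10 | (R)-3-[(tert-butyldimethylsilyl)oxy]-2-methylpropanal | CC(C)(C)[Si](C)(C)OC[C@@H](C)C=O | intermediate
11 | (S)-tert-butyldimethyl[(2-methylbut-3-yn-1-yl)oxy]silane | CC(C)(C)[Si](C)(C)OC[C@@H](C)C#C | intermediate
12 | B-[(1Z,3R)-4-(tert-butyldimethylsilyloxy)-2-iodo-3-methylbut-1-en-1-yl]-9-borabicyclo[3.3.1]nonane | CC(C)(C)[Si](C)(C)OC[C@@H](C)/C(I)=C/B1C2CCCC1CCC2 | intermediate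
13 | (R)-tert-butyl[(3-iodo-2-methylbut-3-en-1-yl)oxy]dimethylsilane | CC(C)(C)[Si](C)(C)OC[C@@H](C)C(I)=C | intermediate
14 | (R)-3-iodo-2-methylbut-3-en-1-ol | OC[C@@H](C)C(I)=C | intermediate
15 | (2S,6Z)-8-[5-(tert-butyldimethylsilyloxy)-2,2-dimethyl-4H-1,3-dioxin-4-yl]-2,6-dimethyl-3-methylideneoct-6-en-4-yn-1-ol (both dioxin epimers) | CC1(C)OC=C(O[Si](C)(C)C(C)(C)C)C(C/C=C(C)\C#CC(=C)[C@H](C)CO)O1 | intermediate
16 | (2Z,5Z,10S)-2-[(tert-butyldimethylsilyl)oxy]-11-hydroxy-6,10-dimethyl-9-methylideneundeca-2,5-dien-7-ynal | O=C/C(O[Si](C)(C)C(C)(C)C)=C/C/C=C(C)\C#CC(=C)[C@H](C)CO | intermediate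
17 | (2Z,5Z)-2-[(tert-butyldimethylsilyl)oxy]-6-methyl-7-[(2Z,4S)-4-methyl-3-methylideneoxolan-2-ylidene]hepta-2,5-dienal | C=C1[C@H](C)CO/C1=C\C(C)=C/C/C=C(\O[Si](C)(C)C(C)(C)C)C=O | intermediate
18 | tricyclic (4+3) adduct: (3aR,7R,8aS)-7-(tert-butyldimethylsilyloxy)-3-methyl-8-oxo hydroazulene, trans-fused, with C4=C5 in a 2,3-dihydrofuran (O on C4; ring CH(CH3) carbon S) | C[C@@H]1COC2=C1C[C@@H](O[Si](C)(C)C(C)(C)C)C(=O)[C@H]1CC=C(C)[C@@H]12 | intermediate
19 | 8-methylidene analogue of 18 | C[C@@H]1COC2=C1C[C@@H](O[Si](C)(C)C(C)(C)C)C(=C)[C@H]1CC=C(C)[C@@H]12 | intermediate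
20 | (3aR,5R,7R,8aS)-7-hydroxy-5-[(2S)-1-hydroxypropan-2-yl]-3-methyl-8-methylidene-3a,5,6,7,8,8a-hexahydroazulen-4(1H)-one | OC[C@@H](C)[C@H]1C[C@@H](O)C(=C)[C@H]2CC=C(C)[C@@H]2C1=O | intermediate
21 | (3aR,4S,5R,7R,8aS)-5-[(2S)-1-hydroxypropan-2-yl]-3-methyl-8-methylidene-1,3a,4,5,6,7,8,8a-octahydroazulene-4,7-diol | OC[C@@H](C)[C@H]1C[C@@H](O)C(=C)[C@H]2CC=C(C)[C@@H]2[C@H]1O | intermediate
22 | (3aR,4S,5R,8aS)-4-hydroxy-5-[(2S)-1-hydroxypropan-2-yl]-3-methyl-8-methylidene-3a,4,5,6,8,8a-hexahydroazulen-7(1H)-one | OC[C@@H](C)[C@H]1CC(=O)C(=C)[C@H]2CC=C(C)[C@@H]2[C@H]1O | intermediate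
23 | (3aR,4S,5R,7S,8aS)-5-[(2S)-1-hydroxypropan-2-yl]-3-methyl-8-methylidene-1,3a,4,5,6,7,8,8a-octahydroazulene-4,7-diol | OC[C@@H](C)[C@H]1C[C@H](O)C(=C)[C@H]2CC=C(C)[C@@H]2[C@H]1O | intermediate
24 | tris(triethylsilyl) ether of 23 | CC[Si](CC)(CC)OC[C@@H](C)[C@H]1C[C@H](O[Si](CC)(CC)CC)C(=C)[C@H]2CC=C(C)[C@@H]2[C@H]1O[Si](CC)(CC)CC | intermediate
25 | (2S)-2-[(3aR,4S,5R,7S,8aS)-3-methyl-8-methylidene-4,7-bis(triethylsilyloxy)-1,3a,4,5,6,7,8,8a-octahydroazulen-5-yl]propanal | O=C[C@@H](C)[C@H]1C[C@H](O[Si](CC)(CC)CC)C(=C)[C@H]2CC=C(C)[C@@H]2[C@H]1O[Si](CC)(CC)CC | intermediate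
26 | 3-methylbut-3-en-2-one | CC(=O)C(C)=C | starting material
27 | trimethyl[(3-methylbuta-1,3-dien-2-yl)oxy]silane | C=C(C)C(=C)O[Si](C)(C)C | intermediate
28 | (5S,6S)-5-hydroxy-2-methyl-6-[(3aR,4S,5R,7S,8aS)-3-methyl-8-methylidene-4,7-bis(triethylsilyloxy)-1,3a,4,5,6,7,8,8a-octahydroazulen-5-yl]hept-1-en-3-one | C=C(C)C(=O)C[C@H](O)[C@@H](C)[C@H]1C[C@H](O[Si](CC)(CC)CC)C(=C)[C@H]2CC=C(C)[C@@H]2[C@H]1O[Si](CC)(CC)CC | intermediate
29 | (2S,3S)-6-methyl-2-[(3aR,4S,5R,7S,8aS)-3-methyl-8-methylidene-4,7-bis(triethylsilyloxy)-1,3a,4,5,6,7,8,8a-octahydroazulen-5-yl]-5-oxohept-6-en-3-yl acetate | C=C(C)C(=O)C[C@H](OC(C)=O)[C@@H](C)[C@H]1C[C@H](O[Si](CC)(CC)CC)C(=C)[C@H]2CC=C(C)[C@@H]2[C@H]1O[Si](CC)(CC)CC | intermediate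
30 | (2S,3S,5R)-5-hydroxy-6-methyl-2-[(3aR,4S,5R,7S,8aS)-3-methyl-8-methylidene-4,7-bis(triethylsilyloxy)-1,3a,4,5,6,7,8,8a-octahydroazulen-5-yl]hept-6-en-3-yl acetate | C=C(C)[C@H](O)C[C@H](OC(C)=O)[C@@H](C)[C@H]1C[C@H](O[Si](CC)(CC)CC)C(=C)[C@H]2CC=C(C)[C@@H]2[C@H]1O[Si](CC)(CC)CC | intermediate
31 | (2S,3S,5R)-2-[(3aR,4S,5R,7S,8aS)-4,7-dihydroxy-3-methyl-8-methylidene-1,3a,4,5,6,7,8,8a-octahydroazulen-5-yl]-5-hydroxy-6-methylhept-6-en-3-yl acetate | C=C(C)[C@H](O)C[C@H](OC(C)=O)[C@@H](C)[C@H]1C[C@H](O)C(=C)[C@H]2CC=C(C)[C@@H]2[C@H]1O | target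

**Step count and risks**

Total step count: 24. Longest linear sequence: 19 steps (from 8: steps 5 to 19 and 21 to 24).

Steps most likely to fail:

1. Step 12. The Lewis acid may decompose or oligomerise the dienyl ether before ring closure, the second bond may close to the six-membered ring ((4+2) instead of (4+3)), or the wrong diene face or a compact transition state may be used. The fallback uses known chemistry, sets out from 17 and comes back at 18. Compound 17 is heated in dilute toluene (80–110 °C) without any Lewis acid, so that an intramolecular Diels–Alder reaction of the locked diene with the enal double bond gives the hydrindene aldehyde F1 (C8 bonded to C6 and carrying OTBS and CHO). F1 is then treated with a Lewis acid such as Me2AlCl at −78 → −20 °C. This should bring about the α-ketol-type 1,2-shift of the allylic carbon C6 from C8 to the aldehyde carbon, with transfer of the silyl group between the two oxygens. This two-stage Diels–Alder/ring-expansion sequence is a known equivalent of the (4+3) cycloaddition for adducts of 2-silyloxyacroleins, and it returns 18.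

2. Step 14. The proton may enter C5 from the methyl-bearing face, the new ketone may epimerise at C5 under acid, or the C2=C3 double bond may move into conjugation with C4=O. The fallback sets out from 20 and comes back at 21. Compound 20 and its C5 epimer F2 are not separated but hydrogenated under Noyori conditions with dynamic kinetic resolution (RuCl2(xylbinap)(daipen), the enantiomer that gives the (4S) carbinol, KOt-Bu (cat.), i-PrOH, H2). The α-centre equilibrates through the enolate while the catalyst reduces only the epimer that leads to the alcohol cis to the side chain, so that C5 and C4 are set together by the catalyst and L-Selectride is not needed; the product is 21.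

3. Step 13. The hindered ketone may enolise (loss of C8a) or fail to react with the titanium reagent. The fallback sets out from 18 and comes back at 19. Addition of Me3SiCH2MgCl in the presence of CeCl3 (THF, −78 → 0 °C; non-basic organocerium addition) gives the β-hydroxysilane F3, and KH in THF at 0 °C then effects the Peterson elimination to 19.

**Further compounds**

F1 | step 12 | intramolecular Diels–Alder adduct of 17: hydrindene carbaldehyde with C8 bonded to C6, OTBS (cis to C1) and CHO on C8, same dihydrofuran and cyclopentene as 18 | C[C@@H]1COC2=C1C[C@](O[Si](C)(C)C(C)(C)C)(C=O)[C@H]1CC=C(C)[C@@H]12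
F2 | step 14 | C5 epimer of 20: (3aR,5S,7R,8aS)-7-hydroxy-5-[(2S)-1-hydroxypropan-2-yl]-3-methyl-8-methylidene-3a,5,6,7,8,8a-hexahydroazulen-4(1H)-one | OC[C@@H](C)[C@@H]1C[C@@H](O)C(=C)[C@H]2CC=C(C)[C@@H]2C1=O
F3 | step 13 | β-hydroxysilane from 18: C8 carries OH and CH2SiMe3 (either C8 epimer) | C[C@@H]1COC2=C1C[C@@H](O[Si](C)(C)C(C)(C)C)C(O)(C[Si](C)(C)C)[C@H]1CC=C(C)[C@@H]12
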